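**Retrosynthetic overview**
- Sceptrin ⇐ its bis(imidazo[1,2-a]pyrimidine) precursor. Both 2-aminoimidazoles stay masked as the bought bicyclic heteroarene and are unveiled last by hydrazine.
- The two amide bonds ⇐ an all-trans cyclobutane-1,2-bis(methanamine) plus an activated 4-bromopyrrole-2-carbonyl donor.
- The two primary amines ⇐ a trans-fused 3,6-diazabicyclo[6.2.0]decane in which a C2-symmetric 1,2-diphenylethane-1,2-diyl unit bridges both nitrogens. This unit acts as a chiral ammonia equivalent and is removed by C–C cleavage.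
- Key disconnection: both new cyclobutane C–C bonds, back to an acyclic N,N'-bis(heteroarylallyl) diamine. One sensitised intramolecular [2+2] closes the eight-membered ring and the cyclobutane and sets all four stereocentres.
- Ring order: heteroaryl rings bought; diazocane and cyclobutane formed together (step 3); diazocane opened (step 4); aminoimidazoles unmasked (step 6).

Assumption: the three heterocyclic and chiral building blocks used as starting materials are catalogue compounds, and sceptrin is drawn as the free base although it is handled as a salt.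

**Step 1**
Reactants: 1 3-bromoimidazo[1,2-a]pyrimidine; 2 acrolein diethyl acetal (3,3-diethoxyprop-1-ene)
Product: 4 (2E)-3-(imidazo[1,2-a]pyrimidin-3-yl)prop-2-enal, via alkenyl diethyl acetal 3 (not isolated)
Conditions: Pd(OAc)2 (3 mol %), Bu4NOAc, K2CO3, KCl, DMF, 90 °C; then 2 M aq. HCl, rt
Reagents that add atoms: water (O)
Why: Heck reaction in its acrolein-acetal form: oxidative addition of the heteroaryl bromide to zerovalent palladium, syn-carbopalladation and β-hydride elimination away from the acetal carbon give the E-alkenyl acetal, which aqueous acid hydrolyses to the conjugated E-enal.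

**Step 2**
Reactants: 4 (2E)-3-(imidazo[1,2-a]pyrimidin-3-yl)prop-2-enal (2 equiv); 5 threo-1,2-diphenylethane-1,2-diamine (one enantiomer, chosen for (1R,8R,9S,10S)-8 in step 3)
Product: 7 threo-N,N'-bis[(2E)-3-(imidazo[1,2-a]pyrimidin-3-yl)prop-2-en-1-yl]-1,2-diphenylethane-1,2-diamine, via bis(enimine) 6 (not isolated)
Conditions: 4 Å MS, CH2Cl2/MeOH, rt, 2 h; then NaBH4, 0 °C
Reagents that add atoms: none
Why: Double reductive amination: a primary 1,2-diamine with two equivalents of aldehyde gives the conjugated bis-imine, which NaBH4 reduces 1,2 at 0 °C before any diaza-Cope rearrangement, so the alkene geometry and the two diamine stereocentres are untouched.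

**Step 3**
Reactants: 7 threo-N,N'-bis[(2E)-3-(imidazo[1,2-a]pyrimidin-3-yl)prop-2-en-1-yl]-1,2-diphenylethane-1,2-diamine
Product: 8 (1R,8R,9S,10S)-9,10-bis(imidazo[1,2-a]pyrimidin-3-yl)-trans-4,5-diphenyl-3,6-diazabicyclo[6.2.0]decane
Conditions: Ir(ppy)3 (2 mol %), degassed MeCN (2 mM), 450 nm LEDs, 25 °C; chromatography
Reagents that add atoms: none
Why: Proposed new method: triplet energy transfer from excited Ir(ppy)3 (too weak an excited-state oxidant, about +0.3 V against SCE, to oxidise the secondary amines) gives a styrene-type triplet on one arm whose β-carbon adds to the β-carbon of the other arm, closing the eight-membered ring and leaving a bis(heteroarylmethyl) 1,4-biradical that collapses to the cyclobutane, so two rings form in one operation; the first bond is reversible and the biradical closes to the least crowded all-trans ring; the gauche N–C–C–N unit of the diamine with both phenyls pseudo-equatorial has a torsion of fixed sign, which in a boat-chair or crown diazocane is relayed to the CH2–C–C–CH2 torsion at the trans ring fusion, with the diamine enantiomer chosen so that the latter torsion is positive, i.e. the (1R,8R) and hence (9S,10S) configuration; the closest known reactions are the Ir(ppy)3-sensitised head-to-head [2+2] dimerisation of imidazopyrimidine-masked hymenidin-type vinyl heteroarenes and the tether-directed intramolecular [2+2] photocycloaddition of dicinnamates of C2-symmetric diols to δ-truxinates.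

**Step 4**
Reactants: 8 (1R,8R,9S,10S)-9,10-bis(imidazo[1,2-a]pyrimidin-3-yl)-trans-4,5-diphenyl-3,6-diazabicyclo[6.2.0]decane
Product: 10 [(1R,2R,3S,4S)-3,4-bis(imidazo[1,2-a]pyrimidin-3-yl)cyclobutane-1,2-diyl]dimethanamine, via bis(N-benzylidene) diamine 9 (not isolated)
Conditions: Pb(OAc)4 (1.1 equiv), CH2Cl2/MeOH 2:1, 0 °C, 15 min; then 1 M aq. HCl, rt; Et2O wash; aq. NaOH
Reagents that add atoms: none
Why: Criegee-type oxidative cleavage of a vicinal diamine: Pb(OAc)4 chelates both nitrogens and fragments the PhCH–CHPh bond to two N-benzylidene imines, which acid hydrolyses to the primary amines; no bond at a cyclobutane stereocentre is touched.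

**Step 5**
Reactants: 10 [(1R,2R,3S,4S)-3,4-bis(imidazo[1,2-a]pyrimidin-3-yl)cyclobutane-1,2-diyl]dimethanamine; 11 2,2,2-trichloro-1-(4-bromo-1H-pyrrol-2-yl)ethan-1-one (2.1 equiv)
Product: 12 N,N'-{[(1R,2R,3S,4S)-3,4-bis(imidazo[1,2-a]pyrimidin-3-yl)cyclobutane-1,2-diyl]bis(methylene)}bis(4-bromo-1H-pyrrole-2-carboxamide)
Conditions: Et3N (0.2 equiv), DMF, 25 °C
Reagents that add atoms: none
Why: Haloform-type N-acylation: the primary amines add to the trichloromethyl ketone and expel CCl3–, giving the pyrrole carboxamides without protecting the pyrrole NH; the ring nitrogens of the heteroarenes are not acylated.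

**Step 6**
Reactants: 12 N,N'-{[(1R,2R,3S,4S)-3,4-bis(imidazo[1,2-a]pyrimidin-3-yl)cyclobutane-1,2-diyl]bis(methylene)}bis(4-bromo-1H-pyrrole-2-carboxamide)
Product: 13 sceptrin
Conditions: N2H4·H2O (excess), EtOH, 80 °C; reversed-phase chromatography (isolated as the bis-HCl salt)
Reagents that add atoms: none
Why: Hydrazinolysis of the imidazo[1,2-a]pyrimidine: hydrazine adds to the electron-poor pyrimidine ring and excises its three-carbon unit as pyrazole, leaving the 2-amino-1H-imidazol-5-yl groups; secondary amides, bromopyrroles and the cyclobutane stereocentres are inert under these conditions.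

**Compound list**
1 | 3-bromoimidazo[1,2-a]pyrimidine | Brc1cnc2ncccn12 | starting material
2 | acrolein diethyl acetal | C=CC(OCC)OCC | starting material
3 | 3-[(1E)-3,3-diethoxyprop-1-en-1-yl]imidazo[1,2-a]pyrimidine | CCOC(OCC)/C=C/c1cnc2ncccn12 | intermediate
4 | (2E)-3-(imidazo[1,2-a]pyrimidin-3-yl)prop-2-enal | O=C/C=C/c1cnc2ncccn12 | intermediate
5 | threo-1,2-diphenylethane-1,2-diamine (one enantiomer; this unit is drawn without its configuration here and in 6–8 and F5) | NC(c1ccccc1)C(N)c1ccccc1 | starting material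
6 | threo-N,N'-bis[(2E)-3-(imidazo[1,2-a]pyrimidin-3-yl)prop-2-en-1-ylidene]-1,2-diphenylethane-1,2-diamine | c1cnc2ncc(/C=C/C=N/C(c3ccccc3)C(/N=C/C=C/c3cnc4ncccn34)c3ccccc3)n2c1 | intermediate
7 | threo-N,N'-bis[(2E)-3-(imidazo[1,2-a]pyrimidin-3-yl)prop-2-en-1-yl]-1,2-diphenylethane-1,2-diamine | c1cnc2ncc(/C=C/CNC(c3ccccc3)C(NC/C=C/c3cnc4ncccn34)c3ccccc3)n2c1 | intermediate
8 | (1R,8R,9S,10S)-9,10-bis(imidazo[1,2-a]pyrimidin-3-yl)-trans-4,5-diphenyl-3,6-diazabicyclo[6.2.0]decane | c1cnc2ncc([C@H]3[C@@H]4CNC(c5ccccc5)C(c5ccccc5)NC[C@H]4[C@@H]3c3cnc4ncccn34)n2c1 | intermediate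
9 | N,N'-{[(1R,2R,3S,4S)-3,4-bis(imidazo[1,2-a]pyrimidin-3-yl)cyclobutane-1,2-diyl]bis(methylene)}bis(1-phenylmethanimine) | c1cnc2ncc([C@H]3[C@H](C/N=C/c4ccccc4)[C@@H](C/N=C/c4ccccc4)[C@@H]3c3cnc4ncccn34)n2c1 | intermediate
10 | [(1R,2R,3S,4S)-3,4-bis(imidazo[1,2-a]pyrimidin-3-yl)cyclobutane-1,2-diyl]dimethanamine | c1cnc2ncc([C@H]3[C@H](CN)[C@@H](CN)[C@@H]3c3cnc4ncccn34)n2c1 | intermediate
11 | 2,2,2-trichloro-1-(4-bromo-1H-pyrrol-2-yl)ethan-1-one | O=C(c1cc(Br)c[nH]1)C(Cl)(Cl)Cl | starting material
12 | N,N'-{[(1R,2R,3S,4S)-3,4-bis(imidazo[1,2-a]pyrimidin-3-yl)cyclobutane-1,2-diyl]bis(methylene)}bis(4-bromo-1H-pyrrole-2-carboxamide) | c1cnc2ncc([C@H]3[C@H](CNC(=O)c4cc(Br)c[nH]4)[C@@H](CNC(=O)c4cc(Br)c[nH]4)[C@@H]3c3cnc4ncccn34)n2c1 | intermediate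
13 | sceptrin, N,N'-{[(1R,2R,3S,4S)-3,4-bis(2-amino-1H-imidazol-5-yl)cyclobutane-1,2-diyl]bis(methylene)}bis(4-bromo-1H-pyrrole-2-carboxamide) | Nc1ncc([C@H]2[C@H](CNC(=O)c3cc(Br)c[nH]3)[C@@H](CNC(=O)c3cc(Br)c[nH]3)[C@@H]2c2cnc(N)[nH]2)[nH]1 | target

**Step count and risks**
Total steps: 6. Longest linear sequence: 6 (1 → 4 → 7 → 8 → 10 → 12 → 13).

Most likely to fail, in order:

**Step 3 (tethered [2+2]).** The eight-membered ring closure from a short-lived triplet may be slow against E/Z isomerisation and oligomerisation. The level of induction is a conformational prediction, not precedent. The two possible cyclobutane antipodes are diastereomers at the stage of 8 and can be separated, and the configuration of 8 should be confirmed (crystal structure of a salt, or comparison of 13 with the natural product) before scale-up.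

Fallback, setting out from 4 and returning at 12: the cyclobutane is made by intermolecular dimerisation and the enantiomers are separated. Enal 4 with NH2OH·HCl/NaOAc gives (2E)-3-(imidazo[1,2-a]pyrimidin-3-yl)prop-2-enal oxime F1. Zn/AcOH reduces it to (2E)-3-(imidazo[1,2-a]pyrimidin-3-yl)prop-2-en-1-amine F2. Acylation with 11 gives the hymenidin surrogate 4-bromo-N-[(2E)-3-(imidazo[1,2-a]pyrimidin-3-yl)prop-2-en-1-yl]-1H-pyrrole-2-carboxamide F3. Ir(ppy)3 under 450 nm light dimerises F3 head-to-head to racemic 12, that is 12 together with its mirror image, the (1S,2S,3R,4R)-configured bis-amide F4. Preparative chromatography on a chiral stationary phase gives 12, and the route resumes with step 6.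

**Step 4 (oxidative tether cleavage).** Pb(OAc)4 may attack the electron-rich heteroarenes or oxidise the other N–CH2 positions.

Fallback, setting out from 8 and returning at 13: the endgame order is inverted so the tether can be removed reductively without a pyrimidine ring present to be over-reduced. Hydrazinolysis of 8 gives (1R,8R,9S,10S)-9,10-bis(2-amino-1H-imidazol-5-yl)-trans-4,5-diphenyl-3,6-diazabicyclo[6.2.0]decane F5. Hydrogenolysis of its two benzylic C–N bonds (Pd(OH)2/C, H2, MeOH/aq. HCl, 40 °C; the tether leaves as 1,2-diphenylethane) gives the tetraamine 5,5'-[(1S,2S,3R,4R)-3,4-bis(aminomethyl)cyclobutane-1,2-diyl]bis(1H-imidazol-2-amine) F6. Acylation of F6 with 11 (DMF, Et3N) takes place only at the two primary alkylamines, as in oroidin-type acylations, and gives 13 directly.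

**Step 1 (Heck reaction).** The N-rich heteroaryl bromide may bind palladium, and β-hydride elimination toward the acetal carbon would give the saturated ester instead of the enal.

Fallback, setting out from 1 and returning at 4: the three-carbon unit is introduced with its geometry already fixed. Stille coupling of 1 with (E)-3-(tributylstannyl)prop-2-en-1-ol (Pd(PPh3)4, CuI, DMF, 80 °C) gives (2E)-3-(imidazo[1,2-a]pyrimidin-3-yl)prop-2-en-1-ol F7. MnO2 in CH2Cl2 oxidises F7 to 4.

**Further compounds**
F1 | step 3 | (2E)-3-(imidazo[1,2-a]pyrimidin-3-yl)prop-2-enal oxime | O/N=C/C=C/c1cnc2ncccn12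
F2 | step 3 | (2E)-3-(imidazo[1,2-a]pyrimidin-3-yl)prop-2-en-1-amine | NC/C=C/c1cnc2ncccn12
F3 | step 3 | 4-bromo-N-[(2E)-3-(imidazo[1,2-a]pyrimidin-3-yl)prop-2-en-1-yl]-1H-pyrrole-2-carboxamide | O=C(NC/C=C/c1cnc2ncccn12)c1cc(Br)c[nH]1
F4 | step 3 | N,N'-{[(1S,2S,3R,4R)-3,4-bis(imidazo[1,2-a]pyrimidin-3-yl)cyclobutane-1,2-diyl]bis(methylene)}bis(4-bromo-1H-pyrrole-2-carboxamide) | c1cnc2ncc([C@@H]3[C@@H](CNC(=O)c4cc(Br)c[nH]4)[C@H](CNC(=O)c4cc(Br)c[nH]4)[C@H]3c3cnc4ncccn34)n2c1
F5 | step 4 | (1R,8R,9S,10S)-9,10-bis(2-amino-1H-imidazol-5-yl)-trans-4,5-diphenyl-3,6-diazabicyclo[6.2.0]decane | Nc1ncc([C@H]2[C@@H]3CNC(c4ccccc4)C(c4ccccc4)NC[C@H]3[C@@H]2c2cnc(N)[nH]2)[nH]1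
F6 | step 4 | 5,5'-[(1S,2S,3R,4R)-3,4-bis(aminomethyl)cyclobutane-1,2-diyl]bis(1H-imidazol-2-amine) | Nc1ncc([C@H]2[C@H](CN)[C@@H](CN)[C@@H]2c2cnc(N)[nH]2)[nH]1
F7 | step 1 | (2E)-3-(imidazo[1,2-a]pyrimidin-3-yl)prop-2-en-1-ol | OC/C=C/c1cnc2ncccn12
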